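## Structural features

The target is a diaryl ether made of two benzene rings and no other ring. Ring A is a methyl benzoate (ester at C1) with a prenyloxy group at C2, a methyl group at C4 and the bridging oxygen at C6. Ring B carries that oxygen at C1', a hydroxymethyl group at C2' and methoxy groups at C4' and C6'. There is no stereocentre and no stereogenic double bond, so no stereocentres stand next to each other and the problem is one of regiocontrol and chemoselectivity. The fragile groups are the prenyl aryl ether (attacked by protic and Lewis acids, rearranged on strong heating, reduced by hydrogenation), the benzylic alcohol, and the methyl ester, which is shielded by two ortho substituents but still open to hydride donors. The real difficulty is the ether oxygen: it lies between three ortho substituents (the C1 ester on ring A, CH2OH and OCH3 on ring B) and ring B is electron-rich, so neither SNAr nor a copper- or palladium-mediated union of two finished arenes is attractive. In addition, four oxygen functions must end up distinct: one prenyl ether, two methyl ethers and one free alcohol. Ring A is a 2,6-dioxygenated 4-methylbenzoate, the pattern that a 3-methoxycarbonyl-2-pyrone and a ketene acetal deliver: C1, C6, C5 and C4 come from pyrone C3, C4, C5 and C6, and C2 and C3 from the acetal carbon and the CH2 of the alkene. Because C6 of ring A is then C4 of the pyrone, a vinylogous acyl carbon, the crowded C–O bond can be made by addition–elimination before ring A exists as an arene.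

## Logic of the disconnections

**17 to 16.** The last bond made is a benzylic C–H bond: the hydroxymethyl group of ring B is traced back to a formyl group. The aldehyde carries this carbon through an acid chloride, a 130 °C step and a boron Lewis acid without protection, which the free alcohol would not tolerate. One functional-group change thus replaces a protection and a deprotection. The forward reduction must take the aldehyde and leave the hindered ester, which a borohydride at 0 °C should do.

**16 to 15.** The O–CH2 bond of the prenyl ether at C2 of ring A is cut. It is cut this late because the prenyl ether is the most acid- and heat-sensitive group and must meet neither the Lewis acid nor the thermal step. The gain is a phenol and a commercial C5 allyl halide. The forward step must alkylate a hydrogen-bonded, salicylate-type phenol on oxygen under a base mild enough for the aldehyde.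

**15 to 14.** The C2 phenol is traced back to its methyl ether, since the key step delivers this oxygen as OCH3. The neighbouring ester makes this methyl group the only one that a chelating Lewis acid removes, so no extra handle is needed. The forward step must cleave one of three aryl methyl ethers and leave the aldehyde intact.

**14 to 10 and 11.** C1–C2 and C3–C4 of ring A are cut, which turns the arene into an electron-poor 2-pyrone and a two-carbon ketene acetal. This removes a whole ring and moves the diaryl ether problem onto a non-aromatic electrophile. The forward cycloaddition must put the acetal carbon next to the ester-bearing carbon, and the aryloxy group at pyrone C4 must survive until CO2 and methanol have left.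

**10 to 6 and 9.** The bond between pyrone C4 and the phenolic oxygen is cut. C4 is a vinylogous acyl carbon flanked by two carbonyl groups, so a phenoxide can be introduced by addition–elimination regardless of ortho crowding. The gain is two small, separately made halves. The forward step needs a leaving group at C4 that the phenoxide cannot attack elsewhere, hence chloride and not a sulfonate.

**6 to 5.** The C–Cl bond is traced back to the enolic C–OH bond. 5 is a vinylogous acid, so this is an acid-to-acid-chloride change. The forward step must avoid aqueous handling of 6.

**5 to 1 and 2.** The C3–C4 bond and the O1–C2 lactone bond of the pyrone are cut, giving a malonate and an acetoacetyl (acylketene) donor. Both are bulk chemicals and the ester at C3 comes from the malonate. The forward step must trap the acylketene on carbon and then close the lactone.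

**9 to 7.** The aryl–CHO bond is cut. 7 already holds both methoxy groups and has a single free ortho position, so no aryl C–O bond to ring B has to be made and the regiochemistry is unambiguous. The forward step needs ortho-selective formylation, which magnesium phenoxide chelation provides.

## Other disconnections considered

**Alternative 1:** The cut runs through O–C6 and C1–C2 of ring A while that ring is still a cyclohexenone.

- Forward step: the potassium salt of 2-({[tert-butyl(dimethyl)silyl]oxy}methyl)-4,6-dimethoxyphenol A3 would add to the β-alkyne carbon of racemic dimethyl 5-methylhept-2-ynedioate A2. The vinyl anion so formed would close onto the remote ester in a Dieckmann step to give racemic methyl 2-[2-({[tert-butyl(dimethyl)silyl]oxy}methyl)-4,6-dimethoxyphenoxy]-4-methyl-6-oxocyclohex-1-ene-1-carboxylate A1. Dehydrogenation, prenylation and desilylation would follow.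
- In favour: like the chosen plan, it makes the crowded C–O bond by conjugate addition and not by joining two arenes; on this point it is the equal of the chosen plan. The C2 oxygen appears as a free phenol after aromatisation, so no demethylation is needed; on this point it is better.
- Against: A2 is not a catalogue compound and needs several steps. The vinyl anion must acylate an unactivated ester faster than it is protonated by A3. The late oxidation of A1 to the arene must spare an electron-rich ring B and a benzylic silyl ether. The methyl-bearing stereocentre of A1 is made only to be destroyed.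
- Comparison: it saves one step at the end but loses more in making A2 and protecting ring B, and its cascade rests on thinner precedent than the pyrone cycloaddition.

**Alternative 2:** The cut is the C1'–C2' bond of ring B, which is unfolded into an open chain.

- Forward step: mild base would fold methyl 2-[(7,7-dimethoxy-2,4,6-trioxoheptyl)oxy]-4-methyl-6-[(3-methylbut-2-en-1-yl)oxy]benzoate A5. The aryloxy-bearing CH2 adds to the ketone next to the acetal, and dehydration and enolisation give methyl 2-[2-(dimethoxymethyl)-4,6-dihydroxyphenoxy]-4-methyl-6-[(3-methylbut-2-en-1-yl)oxy]benzoate A4. Double O-methylation, acetal hydrolysis and reduction would follow.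
- In favour: the ether oxygen is attached to an sp3 carbon by a plain Williamson reaction, so the steric problem disappears; on this point it is better than the chosen plan. Ring A carries its prenyl ether from the start and no demethylation is needed; also better.
- Against: the nucleophile must be the least acidic CH2 of the chain, while the two methylene groups between carbonyls are far more acidic. 2,4,6-Triketones tend to close through oxygen to 4-pyranones. The chain needs several C-acylations of polyanions beside a benzoate, and four steps remain after the key step.
- Comparison: the chosen cycloaddition has one regiochemical outcome set by polarisation, whereas the folding has several competing modes. Both form one ring in the key step (equal). The alternative is longer before and after the key step.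

**Alternative 3:** The cut removes O–C6 and the C1–CO2CH3 bond and leaves ring A as an aryne.

- Forward step: CsF would convert 5-methyl-3-[(3-methylbut-2-en-1-yl)oxy]-2-(trimethylsilyl)phenyl trifluoromethanesulfonate A8 into 5-methyl-3-[(3-methylbut-2-en-1-yl)oxy]benzyne A9. The phenoxide derived from 2-[(methoxycarbonyloxy)methyl]-4,6-dimethoxyphenyl methyl carbonate A7 would add at the aryne carbon remote from the alkoxy group, and the aryl anion next to that group would be acylated by the carbonate. This formal insertion into the ArO–CO2CH3 bond gives methyl 2-{2-[(methoxycarbonyloxy)methyl]-4,6-dimethoxyphenoxy}-4-methyl-6-[(3-methylbut-2-en-1-yl)oxy]benzoate A6. Removal of the benzylic carbonate would end the synthesis.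
- In favour: it is the most convergent plan and sets the three contiguous substituents of ring A in one operation with the prenyl ether in place. Only one step follows the key step, against three in the chosen plan; on this point it is better. Regiocontrol by the inductive effect of the alkoxy group is as dependable as the polarisation control of the cycloaddition; equal.
- Against: A8 needs several steps of its own (silylation, triflation and mono-prenylation of a resorcinol). The prenyl alkene can trap the neighbouring aryne in an intramolecular ene reaction. The aryl anion can be protonated instead of acylated. Fluoride can attack the carbonate, and the doubly ortho-substituted phenoxide is a slow nucleophile.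
- Comparison: the overall step count is similar, but more untested behaviour is concentrated in one step. The chosen plan spends more steps after the key step, each of them routine.

Key step: step 5

Remark: the target is achiral, so the SMILES carry no stereodescriptors except for the transient racemic bicycle 12; 7 is taken as a purchasable phenol.

## Route

**Step 1**
Reactants: 1 dimethyl malonate; 2 2,2,6-trimethyl-4H-1,3-dioxin-4-one
Product: 5 methyl 4-hydroxy-6-methyl-2-oxo-2H-pyran-3-carboxylate, via acetylketene 3 (not isolated), via acylmalonate 4 (not isolated)
Conditions: NaH, DME/PhMe, 0 °C to rt; 2 added slowly at 110 °C; then 1 M HCl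
Reagents that add atoms: none
Why: Retro-[4+2] of 2 above 100 °C releases acetone and acetylketene 3, which the sodium enolate of 1 should trap by C-acylation to 4; the enol oxygen of the terminal ketone then lactonises onto one ester with loss of methanol, the dioxinone counterpart of the acylation of malonates by diketene.

**Step 2**
Reactants: 5 methyl 4-hydroxy-6-methyl-2-oxo-2H-pyran-3-carboxylate
Product: 6 methyl 4-chloro-6-methyl-2-oxo-2H-pyran-3-carboxylate
Conditions: (COCl)2, DMF (cat.), CH2Cl2, 0 °C to rt; evaporate, use crude
Reagents that add atoms: oxalyl chloride, O=C(Cl)C(Cl)=O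
Why: Vilsmeier-type deoxychlorination of a vinylogous acid: the chloroiminium salt activates the enol oxygen and chloride adds at the doubly activated C4 and expels DMF, as in the conversion of 1,3-diones into β-chloroenones; C3 is blocked by the ester, and all by-products are volatile so 6 never meets water.

**Step 3**
Reactants: 7 2,4-dimethoxyphenol
Product: 9 2-hydroxy-3,5-dimethoxybenzaldehyde, via salicyl alcohol 8 (not isolated)
Conditions: MgCl2, Et3N, (CH2O)n, MeCN, reflux; then 1 M HCl
Reagents that add atoms: paraformaldehyde (formaldehyde unit), C=O
Why: Magnesium-mediated ortho-formylation (Casnati–Skattebøl): the magnesium phenoxide delivers formaldehyde to the only free ortho position to give 8, which a second formaldehyde oxidises by hydride transfer to the aldehyde.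

**Step 4**
Reactants: 6 methyl 4-chloro-6-methyl-2-oxo-2H-pyran-3-carboxylate; 9 2-hydroxy-3,5-dimethoxybenzaldehyde
Product: 10 methyl 4-(2-formyl-4,6-dimethoxyphenoxy)-6-methyl-2-oxo-2H-pyran-3-carboxylate
Conditions: K2CO3, 4 Å MS, MeCN, 0 °C to rt
Reagents that add atoms: none
Why: Addition–elimination (vinylic substitution) at a vinylogous acyl chloride: the phenoxide adds to C4, the charge rests on the malonate-like C3, and chloride leaves, as with 4-chlorocoumarin-3-carboxylates and phenols; a chloride offers no sulfur centre for the phenoxide to attack, and attack at C2 or C6 is reversible.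

**Step 5**
Reactants: 10 methyl 4-(2-formyl-4,6-dimethoxyphenoxy)-6-methyl-2-oxo-2H-pyran-3-carboxylate; 11 1,1-dimethoxyethene
Product: 14 methyl 2-(2-formyl-4,6-dimethoxyphenoxy)-6-methoxy-4-methylbenzoate, via bicyclic lactone 12 (not isolated), via cyclohexadiene ketal 13 (not isolated)
Conditions: 11 (5 equiv), PhMe, sealed tube, 130 °C; then 1 M HCl, THF, rt
Reagents that add atoms: none
Why: Inverse-electron-demand Diels–Alder reaction: the 3-ester and the lactone carbonyl make 10 an electron-poor diene across C3–C6, and 11 is the electron-rich 2π partner. Bond formation should be asynchronous, the nucleophilic CH2 of 11 engaging pyrone C6 first while the developing negative charge sits on the malonate-like C3, which then closes onto the acetal carbon; this fixes the regiochemistry (acetal carbon next to the ester-bearing carbon, CH2 next to the methyl-bearing carbon). The new six-membered carbocycle is closed by this intermolecular [4+2] addition to give the bridged lactone 12, whose two bridgehead centres are transient and locked relative to each other by the bicycle, so no stereocentre has to be controlled. Retro-[4+2] loss of CO2 gives diene 13, and 1,2-elimination of methanol, driven by aromatisation, gives 14. The closest known reaction type is the cycloaddition of 3-alkoxycarbonyl-2-pyrones with 1,1-dialkoxyethenes to give 2-alkoxybenzoates. The step needs regioselectivity, secured by the matching polarisation of both partners, and chemoselectivity for C6 over the aryloxy-bearing C4 and over the formyl group: C4 is fully substituted and deactivated by its oxygen donor, the aldehyde is deactivated by two methoxy groups and no Lewis acid is present, and the excess of 11 should take up the liberated methanol. The acidic work-up destroys surplus 11 and returns any aldehyde acetal to the aldehyde.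

**Step 6**
Reactants: 14 methyl 2-(2-formyl-4,6-dimethoxyphenoxy)-6-methoxy-4-methylbenzoate
Product: 15 methyl 2-(2-formyl-4,6-dimethoxyphenoxy)-6-hydroxy-4-methylbenzoate
Conditions: BCl3 (2.5 equiv), CH2Cl2, –78 to 0 °C; then H2O
Reagents that add atoms: none
Why: Chelation-controlled demethylation: boron bridges the ester carbonyl and the ortho methoxy oxygen and chloride removes that methyl group by SN2; the two methoxy groups of ring B have no ortho carbonyl (the aldehyde is flanked by the diaryl ether oxygen and a hydrogen) and should survive at or below 0 °C, and the aldehyde is released on hydrolysis.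

**Step 7**
Reactants: 15 methyl 2-(2-formyl-4,6-dimethoxyphenoxy)-6-hydroxy-4-methylbenzoate
Product: 16 methyl 2-(2-formyl-4,6-dimethoxyphenoxy)-4-methyl-6-[(3-methylbut-2-en-1-yl)oxy]benzoate
Conditions: prenyl bromide, K2CO3, DMF, rt
Reagents that add atoms: 1-bromo-3-methylbut-2-ene (prenyl bromide), CC(C)=CCBr
Why: Williamson ether synthesis: the potassium phenoxide in a dipolar aprotic solvent reacts on oxygen at the primary allylic carbon (SN2), and the base is too weak to disturb the non-enolisable aldehyde or the ester.

**Step 8**
Reactants: 16 methyl 2-(2-formyl-4,6-dimethoxyphenoxy)-4-methyl-6-[(3-methylbut-2-en-1-yl)oxy]benzoate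
Product: 17 methyl 2-[2-(hydroxymethyl)-4,6-dimethoxyphenoxy]-4-methyl-6-[(3-methylbut-2-en-1-yl)oxy]benzoate
Conditions: NaBH4, MeOH/THF, 0 °C; aq. NH4Cl
Reagents that add atoms: none
Why: Chemoselective borohydride reduction: the aryl aldehyde is reduced within minutes at 0 °C, while the doubly ortho-substituted methyl ester, the prenyl alkene and the ethers are inert; the neutral work-up avoids acid at the prenyl ether.

## Compound list

1 | dimethyl malonate | COC(=O)CC(=O)OC | starting material
2 | 2,2,6-trimethyl-4H-1,3-dioxin-4-one | CC1=CC(=O)OC(C)(C)O1 | starting material
3 | acetylketene (3-oxobut-1-en-1-one) | CC(=O)C=C=O | intermediate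
4 | dimethyl 2-(3-oxobutanoyl)propanedioate | COC(=O)C(C(=O)OC)C(=O)CC(C)=O | intermediate
5 | methyl 4-hydroxy-6-methyl-2-oxo-2H-pyran-3-carboxylate | COC(=O)C1=C(O)C=C(C)OC1=O | intermediate
6 | methyl 4-chloro-6-methyl-2-oxo-2H-pyran-3-carboxylate | COC(=O)C1=C(Cl)C=C(C)OC1=O | intermediate
7 | 2,4-dimethoxyphenol | COc1ccc(O)c(OC)c1 | starting material
8 | 2-(hydroxymethyl)-4,6-dimethoxyphenol | COc1cc(CO)c(O)c(OC)c1 | intermediate
9 | 2-hydroxy-3,5-dimethoxybenzaldehyde | COc1cc(OC)c(O)c(C=O)c1 | intermediate
10 | methyl 4-(2-formyl-4,6-dimethoxyphenoxy)-6-methyl-2-oxo-2H-pyran-3-carboxylate | COC(=O)C1=C(Oc2c(C=O)cc(OC)cc2OC)C=C(C)OC1=O | intermediate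
11 | 1,1-dimethoxyethene | C=C(OC)OC | starting material
12 | rac-methyl 5-(2-formyl-4,6-dimethoxyphenoxy)-8,8-dimethoxy-1-methyl-3-oxo-2-oxabicyclo[2.2.2]oct-5-ene-4-carboxylate (racemic, one enantiomer drawn; bridgeheads locked by the bicycle) | COC(=O)[C@]12C(=O)O[C@](C)(CC1(OC)OC)C=C2Oc1c(C=O)cc(OC)cc1OC | intermediate
13 | methyl 2-(2-formyl-4,6-dimethoxyphenoxy)-6,6-dimethoxy-4-methylcyclohexa-1,3-diene-1-carboxylate | COC(=O)C1=C(Oc2c(C=O)cc(OC)cc2OC)C=C(C)CC1(OC)OC | intermediate
14 | methyl 2-(2-formyl-4,6-dimethoxyphenoxy)-6-methoxy-4-methylbenzoate | COC(=O)c1c(OC)cc(C)cc1Oc1c(C=O)cc(OC)cc1OC | intermediate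
15 | methyl 2-(2-formyl-4,6-dimethoxyphenoxy)-6-hydroxy-4-methylbenzoate | COC(=O)c1c(O)cc(C)cc1Oc1c(C=O)cc(OC)cc1OC | intermediate
16 | methyl 2-(2-formyl-4,6-dimethoxyphenoxy)-4-methyl-6-[(3-methylbut-2-en-1-yl)oxy]benzoate | COC(=O)c1c(OCC=C(C)C)cc(C)cc1Oc1c(C=O)cc(OC)cc1OC | intermediate
17 | methyl 2-[2-(hydroxymethyl)-4,6-dimethoxyphenoxy]-4-methyl-6-[(3-methylbut-2-en-1-yl)oxy]benzoate | COC(=O)c1c(OCC=C(C)C)cc(C)cc1Oc1c(CO)cc(OC)cc1OC | target

## Step count and least certain steps

Total step count: 8. Longest linear sequence: 7 steps (steps 1, 2, 4, 5, 6, 7, 8, from 1 and 2 to 17); step 3 is a one-step branch.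

**Step 5 (key step).** The most likely failure is a cycloaddition that is slower than substitution at C4. The aryloxy oxygen raises the diene LUMO and the 6-methyl group hinders the first bond, so the aryloxy group may be exchanged by liberated methanol or by the nucleophilic alkene before the diene is consumed. The formyl group may also be attacked by the ketene acetal at this temperature. The fallback builds ring A on a small 4-alkoxy pyrone and forms the diaryl ether afterwards; it sets out from 6 and 9 and comes back at 14. Methanol and Et3N would convert 6 into methyl 4-methoxy-6-methyl-2-oxo-2H-pyran-3-carboxylate F1. Heating F1 with 11 would lead, through rac-methyl 5,8,8-trimethoxy-1-methyl-3-oxo-2-oxabicyclo[2.2.2]oct-5-ene-4-carboxylate F2 and methyl 2,6,6-trimethoxy-4-methylcyclohexa-1,3-diene-1-carboxylate F3 (neither isolated), to methyl 2,6-dimethoxy-4-methylbenzoate F4. One equivalent of BCl3 would remove a single chelated methyl group to give methyl 2-hydroxy-6-methoxy-4-methylbenzoate F5. Separately, 9 with triflic anhydride and pyridine would give 2-formyl-4,6-dimethoxyphenyl trifluoromethanesulfonate F6. A palladium-catalysed C–O cross-coupling of F5 with F6 (Pd2(dba)3, tBuXPhos, K3PO4, PhMe, 100 °C) would then give 14. The price is the crowded aryl–oxygen coupling that the main route avoids.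

**Step 4.** The most likely failure is sluggish addition–elimination by a hindered phenoxide whose ortho formyl group lowers its nucleophilicity. This leaves time for hydrolysis of the vinylogous acid chloride by traces of water and for ring-opening attack at C6 or C2. The fallback masks the aldehyde to raise the nucleophilicity; it sets out from 9 and comes back at 10. Ethylene glycol with catalytic TsOH under azeotropic removal of water would give 2-(1,3-dioxolan-2-yl)-4,6-dimethoxyphenol F7. Its potassium salt and 6 (K2CO3, MeCN) would give methyl 4-[2-(1,3-dioxolan-2-yl)-4,6-dimethoxyphenoxy]-6-methyl-2-oxo-2H-pyran-3-carboxylate F8. Brief treatment with PPTS in wet acetone at rt should release the aldehyde and give 10.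

**Step 1.** The most likely failure is self-condensation of the acylketene faster than its capture by the heterogeneous malonate enolate, together with O-acylation and incomplete lactonisation. The fallback assembles the pyrone from a ketene dithioacetal and a ketone enolate; it sets out from 1 and comes back at 10, bypassing 5 and 6. K2CO3, CS2 and iodomethane in DMF would give dimethyl 2-[bis(methylsulfanyl)methylidene]propanedioate F9. Acetone with powdered KOH in DMSO would displace one methylsulfanyl group to give dimethyl 2-[1-(methylsulfanyl)-3-oxobutylidene]propanedioate F10 (not isolated), which lactonises to methyl 6-methyl-4-(methylsulfanyl)-2-oxo-2H-pyran-3-carboxylate F11. Two equivalents of mCPBA would give methyl 4-(methanesulfonyl)-6-methyl-2-oxo-2H-pyran-3-carboxylate F12. The potassium salt of 9 would displace methanesulfinate from F12 to give 10.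

**Step 2.** The most likely failure is hydrolysis of the vinylogous acid chloride during concentration and transfer, or electrophilic attack of the chloroiminium reagent at C5 of the pyrone. The fallback replaces the chloride by an isolable, crystalline sulfonate; it sets out from 5 and comes back at 10. Tosyl chloride and Et3N in CH2Cl2 would give methyl 6-methyl-4-{[(4-methylphenyl)sulfonyl]oxy}-2-oxo-2H-pyran-3-carboxylate F13, which would be treated with 9 and K2CO3 as in step 4. The known weakness of this variant is transfer of the sulfonyl group to the phenoxide, which is why it is the second choice.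

## Further compounds

F1 | step 5 | methyl 4-methoxy-6-methyl-2-oxo-2H-pyran-3-carboxylate | COC(=O)C1=C(OC)C=C(C)OC1=O
F2 | step 5 | rac-methyl 5,8,8-trimethoxy-1-methyl-3-oxo-2-oxabicyclo[2.2.2]oct-5-ene-4-carboxylate (racemic, one enantiomer drawn) | COC(=O)[C@]12C(=O)O[C@](C)(CC1(OC)OC)C=C2OC
F3 | step 5 | methyl 2,6,6-trimethoxy-4-methylcyclohexa-1,3-diene-1-carboxylate | COC(=O)C1=C(OC)C=C(C)CC1(OC)OC
F4 | step 5 | methyl 2,6-dimethoxy-4-methylbenzoate | COC(=O)c1c(OC)cc(C)cc1OC
F5 | step 5 | methyl 2-hydroxy-6-methoxy-4-methylbenzoate | COC(=O)c1c(O)cc(C)cc1OC
F6 | step 5 | 2-formyl-4,6-dimethoxyphenyl trifluoromethanesulfonate | COc1cc(OC)c(OS(=O)(=O)C(F)(F)F)c(C=O)c1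
F7 | step 4 | 2-(1,3-dioxolan-2-yl)-4,6-dimethoxyphenol | COc1cc(OC)c(O)c(C2OCCO2)c1
F8 | step 4 | methyl 4-[2-(1,3-dioxolan-2-yl)-4,6-dimethoxyphenoxy]-6-methyl-2-oxo-2H-pyran-3-carboxylate | COC(=O)C1=C(Oc2c(C3OCCO3)cc(OC)cc2OC)C=C(C)OC1=O
F9 | step 1 | dimethyl 2-[bis(methylsulfanyl)methylidene]propanedioate | COC(=O)C(=C(SC)SC)C(=O)OC
F10 | step 1 | dimethyl 2-[1-(methylsulfanyl)-3-oxobutylidene]propanedioate | COC(=O)C(C(=O)OC)=C(SC)CC(C)=O
F11 | step 1 | methyl 6-methyl-4-(methylsulfanyl)-2-oxo-2H-pyran-3-carboxylate | COC(=O)C1=C(SC)C=C(C)OC1=O
F12 | step 1 | methyl 4-(methanesulfonyl)-6-methyl-2-oxo-2H-pyran-3-carboxylate | COC(=O)C1=C(S(C)(=O)=O)C=C(C)OC1=O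
F13 | step 2 | methyl 6-methyl-4-{[(4-methylphenyl)sulfonyl]oxy}-2-oxo-2H-pyran-3-carboxylate | COC(=O)C1=C(OS(=O)(=O)c2ccc(C)cc2)C=C(C)OC1=O
A1 | alternative 1 | racemic methyl 2-[2-({[tert-butyl(dimethyl)silyl]oxy}methyl)-4,6-dimethoxyphenoxy]-4-methyl-6-oxocyclohex-1-ene-1-carboxylate | COC(=O)C1=C(Oc2c(CO[Si](C)(C)C(C)(C)C)cc(OC)cc2OC)CC(C)CC1=O
A2 | alternative 1 | racemic dimethyl 5-methylhept-2-ynedioate | COC(=O)C#CCC(C)CC(=O)OC
A3 | alternative 1 | 2-({[tert-butyl(dimethyl)silyl]oxy}methyl)-4,6-dimethoxyphenol | COc1cc(CO[Si](C)(C)C(C)(C)C)c(O)c(OC)c1
A4 | alternative 2 | methyl 2-[2-(dimethoxymethyl)-4,6-dihydroxyphenoxy]-4-methyl-6-[(3-methylbut-2-en-1-yl)oxy]benzoate | COC(=O)c1c(OCC=C(C)C)cc(C)cc1Oc1c(C(OC)OC)cc(O)cc1O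
A5 | alternative 2 | methyl 2-[(7,7-dimethoxy-2,4,6-trioxoheptyl)oxy]-4-methyl-6-[(3-methylbut-2-en-1-yl)oxy]benzoate | COC(=O)c1c(OCC=C(C)C)cc(C)cc1OCC(=O)CC(=O)CC(=O)C(OC)OC
A6 | alternative 3 | methyl 2-{2-[(methoxycarbonyloxy)methyl]-4,6-dimethoxyphenoxy}-4-methyl-6-[(3-methylbut-2-en-1-yl)oxy]benzoate | COC(=O)c1c(OCC=C(C)C)cc(C)cc1Oc1c(COC(=O)OC)cc(OC)cc1OC
A7 | alternative 3 | 2-[(methoxycarbonyloxy)methyl]-4,6-dimethoxyphenyl methyl carbonate | COC(=O)OCc1cc(OC)cc(OC)c1OC(=O)OC
A8 | alternative 3 | 5-methyl-3-[(3-methylbut-2-en-1-yl)oxy]-2-(trimethylsilyl)phenyl trifluoromethanesulfonate | Cc1cc(OCC=C(C)C)c([Si](C)(C)C)c(OS(=O)(=O)C(F)(F)F)c1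
A9 | alternative 3 | 5-methyl-3-[(3-methylbut-2-en-1-yl)oxy]benzyne | CC1=CC#CC(OCC=C(C)C)=C1
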